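## The problem

Numbering used throughout: ring A = N4–C3–C2–C1–C9a (pyrrolidine); ring B = N4–C5–C6–C7–C8–C9–C9a (azepane); ring C = C9a–C9–C10–C11–C12 (cyclopentane); ring D = O–C14(=O)–C13–C12–C11 (lactone); ring E = C18–C19–C20–C21(=O)–O (lactone on C3). Ethyl sits on C10, methyl groups on C13 and C20.

- Rings A, B and C all meet at the aza-quaternary carbon C9a. Ring D is cis-fused to ring C, and ring E hangs from C3.
- There are nine stereocentres (3S,9R,9aS,10R,11S,12R,13S,18S,20S); six of them are contiguous on rings C and D.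
- Seen on ring C with N4 (on C9a) up: ethyl is up; C8 (on C9), O (on C11), C13 (on C12) and C1 (on C9a) are down. Ring B is therefore trans-fused to ring C, and nitrogen lies on the face opposite to both neighbouring carbon substituents.
- A carbon nucleophile added to a C9a=N bond would enter from that open face and give the wrong epimer. The C–N bond must be the last bond made at C9a.
- At C13 the hydroxyl is exo (syn to H12) and the methyl endo. At C3, C18 is syn to C12 across ring A; the C3/C18 pair is threo and C18/C20 are cis.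
- Relay of control: C11 can set C10 and C9 (trans,trans). Through O11 it can set C12 and C13. C9 and C12 together can set C9a. The bicyclic amine can set C3 and C18, and C18 can set C20.
- Feature that the plan exploits: across the C9a–C12 bond, N4 and C13 are anti, while C13 is syn to O11. A C13 radical tethered to O11 must add to C12 from the lower face, and the C9a radical it leaves is open only from above, where nitrogen belongs. This is an anti carbo-amination of a C12=C9a double bond.
- Fragile groups: ring E (enolisable, epimerisable C20–H), two lactones (no hydride or organometallic reagents late), the tertiary amine (no oxidants) and the tertiary alcohol.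

## Retrosynthesis

**24 from 23.** The only cut is H2 across C19=C20 of ring E. It comes last so that the base-sensitive C20–H never meets an enolate step. The forward reaction must add hydrogen anti to the C3 substituent on C18.

**23 from 18 and 20, through iminium 22.** The C3–C18 bond is cut as a vinylogous Mannich addition, and with it the N4=C3 bond that closes ring A. The neighbouring choices (SN2 closure with a pre-built side chain, or addition to a C18 aldehyde) need more steps and expose ring E to base. This cut adds ring A, ring E, C3 and C18 in one operation; 18 has two rings and two stereocentres fewer. The forward step must attack 22 on the C12 face and give the threo pair.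

**18 from 15, and 15 from 14.** N4–C5 is cut as a reductive amination of the amine released from the tertiary azide. C6=C7 is cut as a cross-metathesis that lengthens the allyl group on C9 by the aldehyde carbon. Ring B is closed on nitrogen because N4 and C8 are trans, which blocks every five-membered alternative. No stereocentre is made.

**14 from 12.** C13–O is cut as an enolate oxidation. It is done while ring D is the only enolisable carbonyl group and the convex face of the cis-bicycle dictates the result.

**12 from 11 (key disconnection).** C12–C13 and C9a–N are cut together. Ring D, the aza-quaternary carbon and the stereocentres C12 and C9a all come from one alkene. Cutting C9a–C1 or C9a–C9 instead would bring carbon in from the open face. A dipolar cut to a nitrone is geometrically impossible (Alternative 3). Precursor 11 is a monocyclic cyclopentene with three stereocentres. The forward reaction needs 5-exo addition at C12 and azide transfer anti to it.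

**11 from 9, 9 from 8, 8 from 6 and 7, 6 from 4.** The ester C–O bond, the silyl ether and the C9a–C1 bond (alkenyl triflate plus alkylzinc) are cut in turn. The triflate comes from the kinetic enolate of ketone 4 on its unsubstituted side. These are functional-group steps; the C1–C3 chain arrives with C3 masked as an acetal.

**4 from 1.** C10–ethyl and C9–allyl are cut as a conjugate addition and enolate allylation on the bought enone 1. The trans,trans triad O11/ethyl/C8 is the pattern this coupling gives, so C10 and C9 are relayed from C11 in one event.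

**20 from 19.** One silylation gives the nucleophile for ring E.

## Roads not taken

**Alternative 1** (the most obvious): cut C9a–C1. Ketone 4 is turned into ketimine A1 and a three-carbon nucleophile is added to the C=N bond; ring A is closed afterwards. The nucleophile would approach anti to the allyl group on C9, so carbon would end up on the upper face and nitrogen below, giving amine A2, the C9a epimer of what is needed. The chosen plan lets nitrogen, not carbon, take the open face. It also avoids enolate alkylation at C12 next to the β-silyloxy group, which would place C13 trans to O11.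

**Alternative 2**: cut N4–C9a and N4–C5 as an intramolecular Schmidt reaction of azido ketone A3, which would give lactam A4 with rings A and B and retention at C9a. A3 already needs the quaternary carbon at a trans ring fusion, which angular alkylation of such ketones does not favour. It also needs all five ring-C stereocentres and ring D, so the precursor is no simpler than the product. A4 then needs its C5 carbonyl removed beside a lactone and has no handle at C3. The chosen key step starts from a monocyclic alkene.

**Alternative 3**: cut C9a–C12 and C13–O as an intramolecular nitrone–alkene cycloaddition of nitrone A5, giving isoxazolidine A6. It would close ring C and deliver the C13 oxygen at once. The N4–O–C13 bridge forces the isoxazolidine to be cis-fused to ring C, so N4 and C13 would be syn on ring C, whereas 24 has them anti. A6 is necessarily epimeric at a ring-fusion carbon (C12 as drawn) and cannot lactonise to ring D. The radical step adds carbon and nitrogen anti across the corresponding alkene.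

Key step: step 6

Remark: compounds 10, 11 and 12 are carried as mixtures at C13; this centre is erased in step 6 and fixed in step 7, so it is left undefined in their SMILES.

## Route

Step 1
Reactants: 1 (R)-4-[(tert-butyldimethylsilyl)oxy]cyclopent-2-en-1-one
Product: 4 (2R,3R,4R)-2-allyl-4-[(tert-butyldimethylsilyl)oxy]-3-ethylcyclopentan-1-one, via copper enolate 2 (not isolated), via triphenyltin enolate 3 (not isolated)
Conditions: EtLi, CuI, PBu3, THF, −78 °C; then HMPA, Ph3SnCl, −78 °C; then allyl iodide, −30 °C
Reagents that add atoms: ethyllithium (CC[Li]); allyl iodide (C=CCI)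
Why: Three-component coupling (conjugate addition, then enolate allylation): the ethylcopper reagent adds to C10 anti to the silyloxy group and tin enolate 3 is allylated at C9 anti to the new ethyl group, so C10 and C9 are both relayed from C11.

Step 2
Reactants: 4 (2R,3R,4R)-2-allyl-4-[(tert-butyldimethylsilyl)oxy]-3-ethylcyclopentan-1-one
Product: 6 (3S,4R,5R)-5-allyl-3-[(tert-butyldimethylsilyl)oxy]-4-ethylcyclopent-1-en-1-yl trifluoromethanesulfonate, via potassium enolate 5 (not isolated)
Conditions: KN(SiMe3)2, THF, −78 °C; then N-(5-chloropyridin-2-yl)bis(trifluoromethanesulfonimide), −78 °C; aq. NH4Cl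
Reagents that add atoms: N-(5-chloropyridin-2-yl)bis(trifluoromethanesulfonimide) (FC(F)(F)S(=O)(=O)N(c1ccc(Cl)cn1)S(=O)(=O)C(F)(F)F)
Why: Kinetic deprotonation by the hindered amide takes a proton from the C12 methylene and not the tertiary C9–H, and O-sulfonylation at −78 °C should trap enolate 5 before the β-silyloxy group on C11 is expelled (enol triflate from a kinetic enolate).

Step 3
Reactants: 6 (3S,4R,5R)-5-allyl-3-[(tert-butyldimethylsilyl)oxy]-4-ethylcyclopent-1-en-1-yl trifluoromethanesulfonate; 7 [2-(1,3-dioxolan-2-yl)ethyl]zinc bromide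
Product: 8 tert-butyl{[(1S,4R,5R)-4-allyl-3-[2-(1,3-dioxolan-2-yl)ethyl]-5-ethylcyclopent-2-en-1-yl]oxy}dimethylsilane
Conditions: Pd(PPh3)4 (5 mol %), THF, 50 °C
Reagents that add atoms: none
Why: Negishi coupling: zerovalent palladium inserts into the alkenyl triflate, the primary alkylzinc transmetalates and reductive elimination forms C9a–C1; no stereocentre is touched.

Step 4
Reactants: 8 tert-butyl{[(1S,4R,5R)-4-allyl-3-[2-(1,3-dioxolan-2-yl)ethyl]-5-ethylcyclopent-2-en-1-yl]oxy}dimethylsilane
Product: 9 (1S,4R,5R)-4-allyl-3-[2-(1,3-dioxolan-2-yl)ethyl]-5-ethylcyclopent-2-en-1-ol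
Conditions: Bu4NF, THF, 0 °C to rt
Reagents that add atoms: none
Why: Fluoride cleaves the silyl ether; the acetal and both alkenes are inert.

Step 5
Reactants: 9 (1S,4R,5R)-4-allyl-3-[2-(1,3-dioxolan-2-yl)ethyl]-5-ethylcyclopent-2-en-1-ol
Product: 11 (1S,4R,5R)-4-allyl-3-[2-(1,3-dioxolan-2-yl)ethyl]-5-ethylcyclopent-2-en-1-yl 2-iodopropanoate (C13 epimers), via bromo ester 10 (not isolated)
Conditions: 2-bromopropanoyl bromide, pyridine, DMAP (cat.), CH2Cl2, 0 °C; then NaI, acetone, rt, dark
Reagents that add atoms: 2-bromopropanoyl bromide (CC(Br)C(=O)Br); sodium iodide ([Na+].[I-])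
Why: Acylation of the allylic alcohol, then Finkelstein exchange to the iodide, which gives up its halogen to tin radicals more readily; C13 is a mixture because it becomes a radical in step 6.

Step 6
Reactants: 11 (1S,4R,5R)-4-allyl-3-[2-(1,3-dioxolan-2-yl)ethyl]-5-ethylcyclopent-2-en-1-yl 2-iodopropanoate
Product: 12 (3aR,4S,5R,6R,6aS)-5-allyl-4-azido-4-[2-(1,3-dioxolan-2-yl)ethyl]-6-ethyl-3-methylhexahydro-2H-cyclopenta[b]furan-2-one (C13 epimers)
Conditions: PhSO2N3 (3 equiv), (Bu3Sn)2 (1.5 equiv), di-tert-butyl hyponitrite (10 mol %), benzene (0.02 M), 80 °C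
Reagents that add atoms: benzenesulfonyl azide ([N-]=[N+]=NS(=O)(=O)c1ccccc1)
Why: Tin-mediated radical carbo-azidation run intramolecularly: Bu3Sn• abstracts iodine from 11, the electrophilic C13 radical adds to C12 of the C12=C9a bond, and the tertiary, nucleophilic C9a radical takes N3 from PhSO2N3, the PhSO2• released regenerating Bu3Sn• from the ditin. The closest known reaction types are carbo-azidation of alkenes with α-iodo esters and sulfonyl azides, iodine-atom-transfer cyclisation of allyl α-iodo esters to γ-lactones, and radical cyclisation–trapping on cyclopentenyl acetals. Ring D closes 5-exo-trig; the radical is tethered to O11 and can only reach the lower face of C12, which fixes C12 with C13 syn to O11 (cis fusion). C9a is set by the azide donor, which meets the planar radical on the upper face, anti to the new C12–C13 bond and to the allyl group on C9, so nitrogen ends up trans to C13 and C8 and the C1 chain is pushed down. C13 forms as a mixture and is corrected in step 7. The step needs exo over endo closure (exo gives the tertiary radical), azidation only after cyclisation (the α-ester radical is polarity-mismatched with the sulfonyl azide, the tertiary alkyl radical is matched), and cyclisation over intermolecular addition to an allyl group (high dilution, alkene held next to the radical).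

Step 7
Reactants: 12 (3aR,4S,5R,6R,6aS)-5-allyl-4-azido-4-[2-(1,3-dioxolan-2-yl)ethyl]-6-ethyl-3-methylhexahydro-2H-cyclopenta[b]furan-2-one
Product: 14 (3S,3aR,4S,5R,6R,6aS)-5-allyl-4-azido-4-[2-(1,3-dioxolan-2-yl)ethyl]-6-ethyl-3-hydroxy-3-methylhexahydro-2H-cyclopenta[b]furan-2-one, via potassium enolate 13 (not isolated)
Conditions: KN(SiMe3)2, THF, −78 °C; then 3-phenyl-2-(phenylsulfonyl)oxaziridine, −78 °C; aq. NH4Cl
Reagents that add atoms: 3-phenyl-2-(phenylsulfonyl)oxaziridine (O=S(=O)(N1OC1c1ccccc1)c1ccccc1)
Why: Enolate oxidation with a Davis oxaziridine: enolate 13 is attacked on the convex face of the cis-bicyclo[3.3.0] unit, anti to C9a on C12, which puts the hydroxyl exo and leaves the methyl endo (13S). Both C13 epimers converge, the tertiary azide has no α-hydrogen, and ring E is not yet present.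

Step 8
Reactants: 14 (3S,3aR,4S,5R,6R,6aS)-5-allyl-4-azido-4-[2-(1,3-dioxolan-2-yl)ethyl]-6-ethyl-3-hydroxy-3-methylhexahydro-2H-cyclopenta[b]furan-2-one
Product: 15 (3S,3aR,4S,5R,6R,6aS)-4-azido-4-[2-(1,3-dioxolan-2-yl)ethyl]-6-ethyl-3-hydroxy-3-methyl-5-[(E)-4-oxobut-2-en-1-yl]hexahydro-2H-cyclopenta[b]furan-2-one
Conditions: (E)-but-2-enal (10 equiv), second-generation Hoveyda–Grubbs catalyst RuCl2(H2IMes)(=CH-C6H4-2-OiPr) (5 mol %), CH2Cl2, 40 °C
Reagents that add atoms: (E)-but-2-enal (C/C=C/C=O)
Why: Olefin cross-metathesis of the terminal allyl group with excess enal gives the (E)-enal and propene, adding C6 and C5; a phosphine-free ruthenium carbene avoids Staudinger reaction with the azide.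

Step 9
Reactants: 15 (3S,3aR,4S,5R,6R,6aS)-4-azido-4-[2-(1,3-dioxolan-2-yl)ethyl]-6-ethyl-3-hydroxy-3-methyl-5-[(E)-4-oxobut-2-en-1-yl]hexahydro-2H-cyclopenta[b]furan-2-one
Product: 18 tricyclic amino lactone with rings B, C and D closed, N4–H, and the 2-(1,3-dioxolan-2-yl)ethyl chain (C1–C3) on C9a (9R,9aS,10R,11S,12R,13S), via amino aldehyde 16 (not isolated), via cyclic imine 17 (not isolated)
Conditions: H2 (1 atm), 10% Pd/C, EtOAc/EtOH (0.01 M), rt
Reagents that add atoms: none
Why: Tandem hydrogenation and intramolecular reductive amination: the enal C=C and the azide are reduced, amine 16 condenses with the C5 aldehyde to seven-membered imine 17, and this is reduced. The trans relation of N4 and C8 rules out five-membered aza-Michael closure, and no stereocentre is formed.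

Step 10
Reactants: 19 3-methylfuran-2(5H)-one
Product: 20 triisopropyl[(3-methylfuran-2-yl)oxy]silane
Conditions: iPr3SiOSO2CF3, Et3N, CH2Cl2, 0 °C
Reagents that add atoms: triisopropylsilyl trifluoromethanesulfonate (CC(C)[Si](OS(=O)(=O)C(F)(F)F)(C(C)C)C(C)C)
Why: Soft enolisation of the butenolide and O-silylation of its dienolate give the 2-silyloxyfuran.

Step 11
Reactants: 18 tricyclic amino lactone (rings B, C, D; acetal chain on C9a); 20 triisopropyl[(3-methylfuran-2-yl)oxy]silane
Product: 23 19,20-didehydro-24, the ring-E butenolide with rings A–D complete (3S,9R,9aS,10R,11S,12R,13S,18S), via amino aldehyde 21 (not isolated), via iminium trifluoroacetate 22 (not isolated)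
Conditions: CF3CO2H/H2O (9:1), 0 °C to rt; concentrate; then 20 (3 equiv), CH2Cl2, −78 to 0 °C; aq. NaHCO3
Reagents that add atoms: none
Why: Acid unmasks the C3 aldehyde, which condenses with N4–H to close ring A as bicyclic iminium 22; the silyloxyfuran then adds through its C5 position (vinylogous Mannich reaction). Attack is expected anti to the C5–C6 bridge of ring B, that is on the C12 face of C3, and the open transition state of such additions favours the threo (3S,18S) pair.

Step 12
Reactants: 23 19,20-didehydro-24
Product: 24 target alkaloid (3S,9R,9aS,10R,11S,12R,13S,18S,20S)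
Conditions: H2 (3 atm), 10% Pd/C, EtOAc, rt
Reagents that add atoms: none
Why: Heterogeneous hydrogenation of the butenolide from the face opposite to the C3 substituent on C18 gives the 18,20-cis lactone (20S); the lactones, tertiary alcohol and amine are inert.

## Compound list

1 | (R)-4-[(tert-butyldimethylsilyl)oxy]cyclopent-2-en-1-one | O=C1C=C[C@H](O[Si](C)(C)C(C)(C)C)C1 | starting material
2 | copper enolate from ethyl addition to 1 (monovalent copper) | CC[C@H]1[C@H](O[Si](C)(C)C(C)(C)C)CC(O[Cu])=C1 | intermediate
3 | triphenyltin enolate | CC[C@H]1[C@H](O[Si](C)(C)C(C)(C)C)CC(O[Sn](c2ccccc2)(c2ccccc2)c2ccccc2)=C1 | intermediate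
4 | (2R,3R,4R)-2-allyl-4-[(tert-butyldimethylsilyl)oxy]-3-ethylcyclopentan-1-one | CC[C@H]1[C@H](O[Si](C)(C)C(C)(C)C)CC(=O)[C@@H]1CC=C | intermediate
5 | potassium enolate of 4 (C9a=C12) | CC[C@H]1[C@H](O[Si](C)(C)C(C)(C)C)C=C([O-])[C@@H]1CC=C.[K+] | intermediate
6 | (3S,4R,5R)-5-allyl-3-[(tert-butyldimethylsilyl)oxy]-4-ethylcyclopent-1-en-1-yl trifluoromethanesulfonate | CC[C@H]1[C@H](O[Si](C)(C)C(C)(C)C)C=C(OS(=O)(=O)C(F)(F)F)[C@@H]1CC=C | intermediate
7 | [2-(1,3-dioxolan-2-yl)ethyl]zinc bromide | Br[Zn]CCC1OCCO1 | starting material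
8 | tert-butyl{[(1S,4R,5R)-4-allyl-3-[2-(1,3-dioxolan-2-yl)ethyl]-5-ethylcyclopent-2-en-1-yl]oxy}dimethylsilane | CC[C@H]1[C@H](O[Si](C)(C)C(C)(C)C)C=C(CCC2OCCO2)[C@@H]1CC=C | intermediate
9 | (1S,4R,5R)-4-allyl-3-[2-(1,3-dioxolan-2-yl)ethyl]-5-ethylcyclopent-2-en-1-ol | CC[C@H]1[C@H](O)C=C(CCC2OCCO2)[C@@H]1CC=C | intermediate
10 | 2-bromopropanoate of 9 (C13 epimers) | CC[C@H]1[C@H](OC(=O)C(C)Br)C=C(CCC2OCCO2)[C@@H]1CC=C | intermediate
11 | 2-iodopropanoate of 9 (C13 epimers) | CC[C@H]1[C@H](OC(=O)C(C)I)C=C(CCC2OCCO2)[C@@H]1CC=C | intermediate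
12 | (3aR,4S,5R,6R,6aS)-5-allyl-4-azido-4-[2-(1,3-dioxolan-2-yl)ethyl]-6-ethyl-3-methylhexahydro-2H-cyclopenta[b]furan-2-one (C13 epimers) | CC[C@H]1[C@@H]2OC(=O)C(C)[C@@H]2[C@](N=[N+]=[N-])(CCC2OCCO2)[C@@H]1CC=C | intermediate
13 | potassium enolate of 12 | CC[C@H]1[C@@H]2OC([O-])=C(C)[C@@H]2[C@](N=[N+]=[N-])(CCC2OCCO2)[C@@H]1CC=C.[K+] | intermediate
14 | (3S,3aR,4S,5R,6R,6aS)-5-allyl-4-azido-4-[2-(1,3-dioxolan-2-yl)ethyl]-6-ethyl-3-hydroxy-3-methylhexahydro-2H-cyclopenta[b]furan-2-one | CC[C@H]1[C@@H]2OC(=O)[C@@](C)(O)[C@@H]2[C@](N=[N+]=[N-])(CCC2OCCO2)[C@@H]1CC=C | intermediate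
15 | (E)-enal from cross-metathesis of 14 | CC[C@H]1[C@@H]2OC(=O)[C@@](C)(O)[C@@H]2[C@](N=[N+]=[N-])(CCC2OCCO2)[C@@H]1C/C=C/C=O | intermediate
16 | saturated amino aldehyde (C9a–NH2, C5 aldehyde) | CC[C@H]1[C@@H]2OC(=O)[C@@](C)(O)[C@@H]2[C@](N)(CCC2OCCO2)[C@@H]1CCCC=O | intermediate
17 | seven-membered cyclic imine (N4=C5) | CC[C@H]1[C@@H]2OC(=O)[C@@](C)(O)[C@@H]2[C@@]3(CCC4OCCO4)N=CCCC[C@H]13 | intermediate
18 | tricyclic amino lactone (rings B, C, D; acetal chain on C9a) | CC[C@H]1[C@@H]2OC(=O)[C@@](C)(O)[C@@H]2[C@@]3(CCC4OCCO4)NCCCC[C@H]13 | intermediate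
19 | 3-methylfuran-2(5H)-one | CC1=CCOC1=O | starting material
20 | triisopropyl[(3-methylfuran-2-yl)oxy]silane | Cc1ccoc1O[Si](C(C)C)(C(C)C)C(C)C | intermediate
21 | amino aldehyde from 18 (C3 aldehyde) | CC[C@H]1[C@@H]2OC(=O)[C@@](C)(O)[C@@H]2[C@@]3(CCC=O)NCCCC[C@H]13 | intermediate
22 | tetracyclic iminium trifluoroacetate (N4=C3) | CC[C@H]1[C@@H]2OC(=O)[C@@](C)(O)[C@@H]2[C@@]23CCC=[N+]2CCCC[C@H]13.[O-]C(=O)C(F)(F)F | intermediate
23 | 19,20-didehydro-24 (ring-E butenolide) | CC[C@H]1[C@@H]2OC(=O)[C@@](C)(O)[C@@H]2[C@@]23CC[C@@H]([C@@H]4C=C(C)C(=O)O4)N2CCCC[C@H]13 | intermediate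
24 | target alkaloid (3S,9R,9aS,10R,11S,12R,13S,18S,20S) | CC[C@H]1[C@@H]2OC(=O)[C@@](C)(O)[C@@H]2[C@@]23CC[C@@H]([C@@H]4C[C@H](C)C(=O)O4)N2CCCC[C@H]13 | target

## Step count and least certain steps

Total step count: 12. Longest linear sequence: 11 steps (steps 1–9, 11 and 12, from 1); step 10 is the one-step side branch.

**Step 6 (key step).** The most likely failure is slow ring closure: the ester prefers the rotamer that holds the C13 radical away from the alkene, so intermolecular addition to the allyl group of a second molecule, or loss of the radical before cyclisation, can compete. Incomplete facial control in the azide transfer is the lesser worry. Fallback: separate C–C from C–N bond formation. Starting from 11, iodine-atom-transfer cyclisation ((Bu3Sn)2 10 mol %, sunlamp, benzene, 80 °C) should give the tertiary iodide F1. Silver-assisted ionisation (AgOSO2CF3, Me3SiN3, CH2Cl2, −40 °C) then lets azide enter the C9a cation from the same open face. The route is rejoined at 12.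

**Step 2.** Enolate 5 may expel the C11 silyloxy group, or deprotonation may lose regiocontrol. Fallback without an enolate: from 4, condensation with N2H4·H2O (EtOH) gives the hydrazone F2. Oxidation with I2 and 1,1,3,3-tetramethylguanidine (Barton iodination) gives the alkenyl iodide F3, with proton loss expected from the less hindered C12. F3 couples with 7 under the conditions of step 3 and the route is rejoined at 8.

**Step 9.** Intermolecular reductive amination (oligomers) may compete, or the reaction may stall at 16 because the trans-fused seven-membered imine forms slowly. Fallback that closes ring B through a C=C bond: from 14, Staudinger reduction (PMe3, THF/H2O) gives the primary amine F4. N-Allylation (allyl bromide, K2CO3, MeCN) gives the diene F5. Ring-closing metathesis of its tosylate salt (second-generation Grubbs catalyst RuCl2(=CHPh)(H2IMes)(PCy3), CH2Cl2, 40 °C) gives the tetrahydroazepine F6. Hydrogenation (H2, Pd/C) then rejoins the route at 18.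

**Step 11.** The silyloxyfuran may attack the wrong face of 22 (C3 epimer), or erythro selectivity may leak at C18. Fallback that fixes C3 before the N4–C3 bond exists and closes ring A by stereospecific substitution:
- From 14, aqueous AcOH frees the azido aldehyde F7.
- An anti-selective vinylogous Mukaiyama aldol reaction with 20 under Ti(OiPr)4/BINOL control (the BINOL enantiomer chosen for the 3R carbinol) gives the hydroxy butenolide F8.
- MsCl/Et3N gives the mesylate F9.
- Cross-metathesis as in step 8 gives the enal F10.
- Hydrogenation as in step 9 also saturates ring E and gives the azepane amino mesylate F11.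
- Heating with iPr2NEt in MeCN closes ring A by SN2 with inversion at C3 and rejoins the route at 24.

## Further compounds

F1 | step 6 | tertiary iodide (C9a–I, ring D closed, C13 epimers) | CC[C@H]1[C@@H]2OC(=O)C(C)[C@@H]2[C@](I)(CCC2OCCO2)[C@@H]1CC=C
F2 | step 2 | hydrazone of 4 | CC[C@H]1[C@H](O[Si](C)(C)C(C)(C)C)CC(=NN)[C@@H]1CC=C
F3 | step 2 | alkenyl iodide (C9a–I, C9a=C12) | CC[C@H]1[C@H](O[Si](C)(C)C(C)(C)C)C=C(I)[C@@H]1CC=C
F4 | step 9 | primary amine from 14 | CC[C@H]1[C@@H]2OC(=O)[C@@](C)(O)[C@@H]2[C@](N)(CCC2OCCO2)[C@@H]1CC=C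
F5 | step 9 | N-allyl amine (diene) | CC[C@H]1[C@@H]2OC(=O)[C@@](C)(O)[C@@H]2[C@](NCC=C)(CCC2OCCO2)[C@@H]1CC=C
F6 | step 9 | tetrahydroazepine (C6=C7) | CC[C@H]1[C@@H]2OC(=O)[C@@](C)(O)[C@@H]2[C@@]3(CCC4OCCO4)NCC=CC[C@H]13
F7 | step 11 | azido aldehyde (C3 aldehyde) | CC[C@H]1[C@@H]2OC(=O)[C@@](C)(O)[C@@H]2[C@](N=[N+]=[N-])(CCC=O)[C@@H]1CC=C
F8 | step 11 | (3R,18S)-hydroxy butenolide | CC[C@H]1[C@@H]2OC(=O)[C@@](C)(O)[C@@H]2[C@](N=[N+]=[N-])(CC[C@@H](O)[C@@H]2C=C(C)C(=O)O2)[C@@H]1CC=C
F9 | step 11 | C3 mesylate of F8 | CC[C@H]1[C@@H]2OC(=O)[C@@](C)(O)[C@@H]2[C@](N=[N+]=[N-])(CC[C@@H](OS(C)(=O)=O)[C@@H]2C=C(C)C(=O)O2)[C@@H]1CC=C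
F10 | step 11 | (E)-enal from cross-metathesis of F9 | CC[C@H]1[C@@H]2OC(=O)[C@@](C)(O)[C@@H]2[C@](N=[N+]=[N-])(CC[C@@H](OS(C)(=O)=O)[C@@H]2C=C(C)C(=O)O2)[C@@H]1C/C=C/C=O
F11 | step 11 | azepane amino mesylate with ring E saturated | CC[C@H]1[C@@H]2OC(=O)[C@@](C)(O)[C@@H]2[C@@]3(CC[C@@H](OS(C)(=O)=O)[C@@H]4C[C@H](C)C(=O)O4)NCCCC[C@H]13
A1 | alternative 1 | N-benzyl ketimine of 4 (imine geometry not defined) | CC[C@H]1[C@H](O[Si](C)(C)C(C)(C)C)CC(=NCc2ccccc2)[C@@H]1CC=C
A2 | alternative 1 | allyl adduct, C9a epimer (carbon up, nitrogen down) | CC[C@H]1[C@H](O[Si](C)(C)C(C)(C)C)C[C@](CC=C)(NCc2ccccc2)[C@@H]1CC=C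
A3 | alternative 2 | trans-fused azido ketone with ring D (C13 not defined) | CC[C@H]1[C@@H]2OC(=O)C(C)[C@@H]2[C@@]2(CCCN=[N+]=[N-])C(=O)CCC[C@H]12
A4 | alternative 2 | Schmidt lactam (rings A–D, C5 carbonyl, C13 not defined) | CC[C@H]1[C@@H]2OC(=O)C(C)[C@@H]2[C@@]23CCCN2C(=O)CCC[C@H]13
A5 | alternative 3 | pyrroline N-oxide with (E)-enoate chain | CC[C@@H]([C@H](O[Si](C)(C)C(C)(C)C)/C=C(\C)C(=O)OC)[C@@H](CC=C)C1=[N+]([O-])CCC1
A6 | alternative 3 | cis-fused isoxazolidine (N4 and C13 syn on ring C, 12-epi) | CC[C@H]1[C@H](O[Si](C)(C)C(C)(C)C)[C@H]2[C@](C)(C(=O)OC)ON3CCC[C@]23[C@@H]1CC=C
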